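## Retrosynthetic overview

1. Chiricanine C (9) comes from protodecarboxylation of stilbene-2-carboxylic acid 8. The CO2H occupies, and so blocks, the one ring position that must remain C–H.
2. Acid 8 comes from E1cB opening of 3-phenyl-3,4-dihydroisocoumarin 7. The lactone masks both the E-stilbene and the acid.
3. Lactone 7 comes from double Stille prenylation of 5,7-diiodide 5, which comes from exhaustive iodination of 3. The only two free activated ring positions in 3 are the two prenyl sites.
4. Lactone 3 comes from the ortho-toluate dianion of sparassol (1), whose OMe/OH pattern is already differentiated, plus benzaldehyde (2).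
5. Rings: both arenes are purchased. The only ring formed is the temporary δ-lactone (step 1), which is opened again in step 4.

**Assumptions**
- The target has no stereocentre, so it is achiral and "single enantiomer" does not apply. The only stereoelement is the E-alkene, set in step 4.
- Sparassol (methyl 2-hydroxy-4-methoxy-6-methylbenzoate) and tributyl(prenyl)stannane are taken as catalogue items.

## Route

**Step 1**
Reactants: 1 methyl 2-hydroxy-4-methoxy-6-methylbenzoate (sparassol); 2 benzaldehyde
Product: 3 (±)-8-hydroxy-6-methoxy-3-phenyl-3,4-dihydroisocoumarin (isochroman-1-one)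
Conditions: LDA (2.3 equiv), THF, −78 °C, 1 h; 2 (1.2 equiv), −78 → 0 °C; 1 M HCl work-up
Reagents that add atoms: benzaldehyde, O=Cc1ccccc1
Why: This is a lateral (ortho-toluate) lithiation followed by aldol addition and lactonisation: LDA forms the phenoxide/benzylic dianion (only the C6-CH3 is vinylogously acidified by the ester, and the phenoxide suppresses self-condensation), the anion adds to PhCHO, the alkoxide expels MeOH from the ester, and the new C3 centre is racemic but is destroyed in step 4.

**Step 2**
Reactants: 3; 4 N-iodosuccinimide
Product: 5 (±)-8-hydroxy-5,7-diiodo-6-methoxy-3-phenyl-3,4-dihydroisocoumarin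
Conditions: NIS (2.3 equiv), TFA (0.3 equiv), MeCN, 0 °C → rt, dark
Reagents that add atoms: N-iodosuccinimide, O=C1CCC(=O)N1I
Why: In this electrophilic aromatic iodination C5 and C7 are the only open positions on the OH/OMe-activated ring, so exhaustive iodination gives a single regioisomer, while the phenyl ring is unactivated and no alkene is yet present.

**Step 3**
Reactants: 5; 6 tributyl(3-methylbut-2-en-1-yl)stannane
Product: 7 (±)-8-hydroxy-6-methoxy-5,7-bis(3-methylbut-2-en-1-yl)-3-phenyl-3,4-dihydroisocoumarin
Conditions: 6 (3 equiv), Pd2(dba)3 (5 mol %), AsPh3 (40 mol %), CuI (20 mol %), degassed DMF, 75 °C; aq KF work-up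
Reagents that add atoms: tributyl(prenyl)stannane, CCCC[Sn](CCCC)(CCCC)CC=C(C)C
Why: This is a double Stille coupling under neutral, Cu-accelerated conditions that spare the lactone and the chelated phenol, and reductive elimination from the hindered aryl(allyl)Pd occurs at the less substituted allyl terminus to give linear prenyl rather than reverse prenyl.

**Step 4**
Reactants: 7
Product: 8 2-hydroxy-4-methoxy-3,5-bis(3-methylbut-2-en-1-yl)-6-[(E)-2-phenylethenyl]benzoic acid
Conditions: LDA (2.5 equiv), THF, −78 → 0 °C; cold 10 % citric acid, used crude
Reagents that add atoms: none
Why: This is an E1cB lactone opening: deprotonation at C4 gives the same type of toluate anion as in step 1, which expels the β-carboxylate, and elimination through the conformer with pseudo-equatorial phenyl (aryl and Ph anti) gives the thermodynamically preferred E-stilbene without touching the prenyl groups at low temperature.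

**Step 5**
Reactants: 8
Product: 9 chiricanine C, 3-methoxy-2,4-bis(3-methylbut-2-en-1-yl)-5-[(E)-2-phenylethenyl]phenol
Conditions: DMF, 130 °C, N2, dark, 2 h
Reagents that add atoms: none
Why: This is a thermal protodecarboxylation of a di-ortho-substituted, electron-rich salicylic acid by ipso-protonation (assisted by the o-OH and p-OMe) and loss of CO2, and the acid-free, light-free medium avoids chroman formation from the o-prenylphenol and E→Z isomerisation.

## Compound list

| No. | Name | SMILES | Role |
|---|---|---|---|
| 1 | methyl 2-hydroxy-4-methoxy-6-methylbenzoate (sparassol) | COC(=O)c1c(C)cc(OC)cc1O | starting material |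
| 2 | benzaldehyde | O=Cc1ccccc1 | starting material |
| 3 | (±)-8-hydroxy-6-methoxy-3-phenyl-3,4-dihydroisocoumarin | O=C1OC(c2ccccc2)Cc2cc(OC)cc(O)c21 | intermediate (racemic) |
| 4 | N-iodosuccinimide | O=C1CCC(=O)N1I | starting material (reagent) |
| 5 | (±)-8-hydroxy-5,7-diiodo-6-methoxy-3-phenyl-3,4-dihydroisocoumarin | O=C1OC(c2ccccc2)Cc2c(I)c(OC)c(I)c(O)c21 | intermediate (racemic) |
| 6 | tributyl(3-methylbut-2-en-1-yl)stannane | CCCC[Sn](CCCC)(CCCC)CC=C(C)C | starting material |
| 7 | (±)-8-hydroxy-6-methoxy-5,7-diprenyl-3-phenyl-3,4-dihydroisocoumarin | O=C1OC(c2ccccc2)Cc2c(CC=C(C)C)c(OC)c(CC=C(C)C)c(O)c21 | intermediate (racemic) |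
| 8 | 2-hydroxy-4-methoxy-3,5-diprenyl-6-[(E)-styryl]benzoic acid | OC(=O)c1c(O)c(CC=C(C)C)c(OC)c(CC=C(C)C)c1/C=C/c1ccccc1 | intermediate |
| 9 | chiricanine C | COc1c(CC=C(C)C)c(O)cc(/C=C/c2ccccc2)c1CC=C(C)C | target |

## Summary

- **Total steps:** 5
- **Longest linear sequence:** 5
- No protecting groups are used.

## Steps most likely to fail

1. **Step 3, double Stille at two di-ortho-substituted C–I bonds.** The risks are protodeiodination, incomplete second coupling and some reverse-prenyl product. Fallback: couple 5 twice with allyltributylstannane, which has no α/γ ambiguity and is less hindered. Then convert both allyl groups to prenyl by cross-metathesis with 2-methyl-2-butene (Grubbs II). This is done at the lactone stage, where no stilbene alkene can interfere.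
2. **Step 1, phenoxide/toluate dianion condensation.** The risks are sluggish second deprotonation, retro-aldol and slow lactonisation. Fallback: start from methyl 2,4-dimethoxy-6-methylbenzoate and use the ordinary monoanion with PhCHO to give the 6,8-dimethoxy lactone. Then cleave only the C8 (peri) methyl ether with BCl3, using chelation to the lactone carbonyl, to reach the same compound 3 before any prenyl group is present. This adds one step.
3. **Step 4, E1cB opening next to the C5-prenyl group.** The risks are hindered deprotonation, base-induced prenyl isomerisation and relactonisation on acidification. Fallback: build the alkene by olefination instead of elimination.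
   - Acetylate and ring-diiodinate sparassol.
   - Brominate the benzylic position with NBS/AIBN, then carry out an Arbuzov reaction.
   - Perform the HWE reaction with PhCHO to give the E-stilbene ester.
   - Carry out the double Stille prenylation.
   - Finish with nucleophilic ester cleavage and decarboxylation.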